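**Plan**

1. Cuts: C6–C7 (ring A to the chain, made last), C11=C12 (Horner–Wadsworth–Emmons), C11'=C12' (Wittig), C9'–C10' (vinyl addition to an α-ionone ketone) and both ester C–O bonds.
2. Enabling feature: in ring A, C6 is the carbonyl carbon of a 2,2,6-trimethylcyclohexanone whose second α-carbon C1 is quaternary, so a single enol triflate fixes the C5=C6 double bond and puts a leaving group on C6; C7 is the tin-bearing end of an (E)-alkenylstannane.
3. Forward: ring A comes ready-made from actinol (ester, then triflate); ring B comes ready-made from (R)-α-ionone and its side chain grows C13 → C15 → C25 → C31. The C31 nonaenylstannane and the ring A triflate, each already carrying its myristate, are joined in the last step, which gives the target itself.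
4. Stereochemistry: C3 from (4R,6R)-actinol; C6' from (R)-α-ionone; C3' from a catalyst-controlled CBS reduction of the ring enone; E alkenes from syn-hydrostannation, E-selective olefinations, iodine equilibration and a stereoretentive coupling.

Key step: step 15

Assumption: (R)-(+)-α-ionone of high enantiomeric purity and (2E,4E,6E)-2,7-dimethylocta-2,4,6-trienedial (the industrial C10 carotenoid building block) are taken as purchasable. Carotenoid numbering is used throughout (ring A = C1–C6, ring B = C1'–C6').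

**Route**

Step 1
Reactants: 1 (4R,6R)-4-hydroxy-2,2,6-trimethylcyclohexan-1-one (actinol)
Product: 2 (1R,5R)-3,3,5-trimethyl-4-oxocyclohexyl tetradecanoate
Conditions: C13H27COCl, pyridine, DMAP (cat.), CH2Cl2, 0 °C → rt
Reagents that add atoms: tetradecanoyl chloride CCCCCCCCCCCCCC(=O)Cl
Why: DMAP-catalysed O-acylation of the unhindered secondary alcohol leaves the carbinol centre untouched; the epimerisable methyl-bearing centre is erased in step 2.

Step 2
Reactants: 2 (1R,5R)-3,3,5-trimethyl-4-oxocyclohexyl tetradecanoate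
Product: 3 (4R)-2,6,6-trimethyl-4-(tetradecanoyloxy)cyclohex-1-en-1-yl trifluoromethanesulfonate
Conditions: Tf2O, 2,6-di-tert-butyl-4-methylpyridine, CH2Cl2, 0 °C → rt
Reagents that add atoms: trifluoromethanesulfonic anhydride FC(F)(F)S(=O)(=O)OS(=O)(=O)C(F)(F)F
Why: Electrophilic enol triflate formation (Stang conditions): O-sulfonylation of the ketone and loss of its only α-hydrogen (the other α-carbon is quaternary) should give one tetrasubstituted enol triflate, and the hindered non-nucleophilic base leaves the ester alone.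

Step 3
Reactants: 4 (2E)-3-methylpent-2-en-4-yn-1-ol
Product: 5 (2E,4E)-3-methyl-5-(tributylstannyl)penta-2,4-dien-1-ol
Conditions: Bu3SnH, PdCl2(PPh3)2 (cat.), THF, 0 °C
Reagents that add atoms: tributyltin hydride CCCC[SnH](CCCC)CCCC
Why: Palladium-catalysed syn-hydrostannation of the terminal alkyne of a conjugated enyne should place tin on the terminal carbon and make the new alkene E; any internal regioisomer should be removable by chromatography.

Step 4
Reactants: 5 (2E,4E)-3-methyl-5-(tributylstannyl)penta-2,4-dien-1-ol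
Product: 6 tributyl[(1E,3E)-5-bromo-3-methylpenta-1,3-dien-1-yl]stannane
Conditions: CBr4, PPh3, CH2Cl2, –20 → 0 °C
Reagents that add atoms: carbon tetrabromide BrC(Br)(Br)Br
Why: Appel bromination of the primary allylic alcohol runs under neutral conditions that spare the acid-labile C–Sn bond.

Step 5
Reactants: 6 tributyl[(1E,3E)-5-bromo-3-methylpenta-1,3-dien-1-yl]stannane
Product: 7 diethyl [(2E,4E)-3-methyl-5-(tributylstannyl)penta-2,4-dien-1-yl]phosphonate
Conditions: P(OEt)3 (neat), 90 °C
Reagents that add atoms: triethyl phosphite CCOP(OCC)OCC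
Why: Michaelis–Arbuzov reaction at the unhindered primary allylic bromide proceeds by SN2 attack and should keep both alkene geometries.

Step 6
Reactants: 8 (R)-α-ionone, (3E)-4-[(1R)-2,6,6-trimethylcyclohex-2-en-1-yl]but-3-en-2-one
Product: 9 2-methyl-2-[(E)-2-[(1R)-2,6,6-trimethylcyclohex-2-en-1-yl]ethenyl]-1,3-dioxolane
Conditions: Me3SiOCH2CH2OSiMe3, Me3SiOTf (cat.), CH2Cl2, –78 °C; pyridine quench
Reagents that add atoms: 1,2-bis(trimethylsilyloxy)ethane C[Si](C)(C)OCCO[Si](C)(C)C
Why: Noyori ketalisation at low temperature masks the side-chain enone without acid-promoted migration of the C4'=C5' or C7'=C8' double bonds and without loss of the C6' configuration.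

Step 7
Reactants: 9 2-methyl-2-[(E)-2-[(1R)-2,6,6-trimethylcyclohex-2-en-1-yl]ethenyl]-1,3-dioxolane
Product: 10 (4R)-3,5,5-trimethyl-4-[(E)-2-(2-methyl-1,3-dioxolan-2-yl)ethenyl]cyclohex-2-en-1-one
Conditions: t-BuOOH, Rh2(cap)4 (dirhodium tetracaprolactamate, cat.), K2CO3, CH2Cl2, rt
Reagents that add atoms: tert-butyl hydroperoxide CC(C)(C)OO
Why: Rhodium-catalysed allylic C–H oxidation (peroxyl radical chain) should convert the only unhindered allylic methylene, ring C3', into the enone, while the C6'–H next to the quaternary C1' is shielded and the near-neutral medium should not epimerise C6'.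

Step 8
Reactants: 10 (4R)-3,5,5-trimethyl-4-[(E)-2-(2-methyl-1,3-dioxolan-2-yl)ethenyl]cyclohex-2-en-1-one
Product: 11 (1R,4R)-3,5,5-trimethyl-4-[(E)-2-(2-methyl-1,3-dioxolan-2-yl)ethenyl]cyclohex-2-en-1-ol
Conditions: (S)-2-methyl-CBS-oxazaborolidine (cat.), catecholborane, toluene, –78 °C; MeOH, then aq. NaOH wash
Reagents that add atoms: none
Why: Corey–Bakshi–Shibata reduction: the (S)-oxazaborolidine should bind the enone with the alkenyl arm (C4') as the large group and deliver hydride to the face that gives the (3'R) allylic alcohol under catalyst control, which with the fixed (6'R) centre is the 3',6'-trans isomer; catecholborane should give 1,2-reduction only.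

Step 9
Reactants: 11 (1R,4R)-3,5,5-trimethyl-4-[(E)-2-(2-methyl-1,3-dioxolan-2-yl)ethenyl]cyclohex-2-en-1-ol
Product: 12 (3R,6R)-3-hydroxy-α-ionone, (3E)-4-[(1R,4R)-4-hydroxy-2,6,6-trimethylcyclohex-2-en-1-yl]but-3-en-2-one
Conditions: pyridinium p-toluenesulfonate (cat.), acetone/H2O, rt
Reagents that add atoms: water O
Why: Mild acid hydrolysis of the allylic dioxolane should free the methyl ketone under conditions too weak to ionise the ring allylic alcohol.

Step 10
Reactants: 12 (3R,6R)-3-hydroxy-α-ionone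
Product: 13 (1R,4R)-4-[(1E)-3-hydroxy-3-methylpenta-1,4-dien-1-yl]-3,5,5-trimethylcyclohex-2-en-1-ol (both epimers at the new tertiary carbinol)
Conditions: CH2=CHMgBr (excess), THF, –78 → 0 °C; then H2O
Reagents that add atoms: vinylmagnesium bromide C=C[Mg]Br
Why: Grignard 1,2-addition to the methyl enone (the first equivalent is consumed by the hydroxyl group) should give the tertiary divinyl carbinol; its new centre is irrelevant because it becomes sp2 in step 12.

Step 11
Reactants: 13 (1R,4R)-4-[(1E)-3-hydroxy-3-methylpenta-1,4-dien-1-yl]-3,5,5-trimethylcyclohex-2-en-1-ol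
Product: 14 (1R,4R)-4-[(1E)-3-hydroxy-3-methylpenta-1,4-dien-1-yl]-3,5,5-trimethylcyclohex-2-en-1-yl tetradecanoate
Conditions: C13H27COCl (1 equiv), pyridine, DMAP (cat.), CH2Cl2, 0 °C
Reagents that add atoms: tetradecanoyl chloride CCCCCCCCCCCCCC(=O)Cl
Why: DMAP-catalysed acylation should be chemoselective for the secondary allylic alcohol, with retention at C3', because the tertiary carbinol is too hindered to react.

Step 12
Reactants: 14 (1R,4R)-4-[(1E)-3-hydroxy-3-methylpenta-1,4-dien-1-yl]-3,5,5-trimethylcyclohex-2-en-1-yl tetradecanoate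
Product: 15 [(2E,4E)-3-methyl-5-[(1R,4R)-2,6,6-trimethyl-4-(tetradecanoyloxy)cyclohex-2-en-1-yl]penta-2,4-dien-1-yl]triphenylphosphonium bromide
Conditions: PPh3·HBr, CH2Cl2/MeOH, 0 °C → rt; crystallisation
Reagents that add atoms: triphenylphosphine hydrobromide [Br-].c1ccc(cc1)[PH+](c1ccccc1)c1ccccc1
Why: Classical C15 Wittig salt formation: ionisation of the tertiary bis-allylic alcohol gives a pentadienyl cation that triphenylphosphine should capture at the unhindered primary terminus C11' to give the conjugated (9'E) salt, while the ring allylic ester is far less prone to ionise.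

Step 13
Reactants: 15 [(2E,4E)-3-methyl-5-[(1R,4R)-2,6,6-trimethyl-4-(tetradecanoyloxy)cyclohex-2-en-1-yl]penta-2,4-dien-1-yl]triphenylphosphonium bromide; 16 (2E,4E,6E)-2,7-dimethylocta-2,4,6-trienedial
Product: 18 (2E,4E,6E,8E,10E,12E)-2,7,11-trimethyl-13-[(1R,4R)-2,6,6-trimethyl-4-(tetradecanoyloxy)cyclohex-2-en-1-yl]trideca-2,4,6,8,10,12-hexaenal (C25 aldehyde), via phosphonium ylide 17 (not isolated)
Conditions: NaN(SiMe3)2, THF, –78 °C; inverse addition to 16 (excess), –78 → 0 °C; then I2 (cat.), CH2Cl2, rt, daylight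
Reagents that add atoms: none
Why: Wittig olefination of one aldehyde group of the symmetrical dialdehyde, with mono-selectivity secured by inverse addition to excess 16, followed by iodine-catalysed equilibration of the new C11'=C12' bond to E.

Step 14
Reactants: 18 C25 aldehyde; 7 diethyl [(2E,4E)-3-methyl-5-(tributylstannyl)penta-2,4-dien-1-yl]phosphonate
Product: 20 tributyl[(1E,3E,5E,7E,9E,11E,13E,15E,17E)-3,7,12,16-tetramethyl-18-[(1R,4R)-2,6,6-trimethyl-4-(tetradecanoyloxy)cyclohex-2-en-1-yl]octadeca-1,3,5,7,9,11,13,15,17-nonaen-1-yl]stannane (C31 stannane), via sodium phosphonate carbanion 19 (not isolated)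
Conditions: 7, NaN(SiMe3)2, THF, –78 °C; then 18, –78 → 0 °C; dark
Reagents that add atoms: none
Why: Horner–Wadsworth–Emmons olefination of the α-methyl enal with an allylic phosphonate carbanion should be E-selective at the new C11=C12 bond; the amide base avoids tin–lithium exchange and the ester is untouched at low temperature.

Step 15
Reactants: 20 C31 stannane; 3 (4R)-2,6,6-trimethyl-4-(tetradecanoyloxy)cyclohex-1-en-1-yl trifluoromethanesulfonate
Product: 21 lutein dimyristate, (3R,3'R,6'R)-β,ε-carotene-3,3'-diyl ditetradecanoate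
Conditions: Pd2(dba)3 (cat.), AsPh3, NMP, 50 °C, argon, dark
Reagents that add atoms: none
Why: Stille coupling: zerovalent palladium inserts into the C6–OTf bond of 3 to give a cationic divalent alkenylpalladium species, the (E)-alkenyl group of 20 is transferred from tin in the rate-limiting transmetalation (helped by the weakly bound AsPh3 and the polar solvent), and reductive elimination forms C6–C7 with retention at both sp2 carbons. The closest known reaction type is the Stille coupling of hindered 2,6,6-trimethylcyclohexenyl triflates with dienyl- and polyenylstannanes used for retinoids. No ring is closed and no stereocentre is formed: C3, C3' and C6' are carried in unchanged, and the position of the ring A double bond is fixed by the triflate, which could only form toward C5. The step needs retention of the 7E geometry and of the all-E polyene, which the stereoretentive transmetalation and reductive elimination together with exclusion of light should secure. It also needs oxidative addition at the vinyl triflate to outrun ionisation of the allylic myristate at C3' by zerovalent palladium; the phosphine-free, weakly donating catalyst and the hindered allyl termini of ring B (C5' fully substituted beside the quaternary C1') should secure this. Both esters are inert to these neutral conditions, so the coupling should deliver the target directly.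

**Compound list**

1 | (4R,6R)-4-hydroxy-2,2,6-trimethylcyclohexan-1-one (actinol) | C[C@@H]1C[C@@H](O)CC(C)(C)C1=O | starting material
2 | (1R,5R)-3,3,5-trimethyl-4-oxocyclohexyl tetradecanoate | C[C@@H]1C[C@@H](OC(=O)CCCCCCCCCCCCC)CC(C)(C)C1=O | intermediate
3 | (4R)-2,6,6-trimethyl-4-(tetradecanoyloxy)cyclohex-1-en-1-yl trifluoromethanesulfonate | CCCCCCCCCCCCCC(=O)O[C@@H]1CC(C)=C(OS(=O)(=O)C(F)(F)F)C(C)(C)C1 | intermediate
4 | (2E)-3-methylpent-2-en-4-yn-1-ol | C#C/C(C)=C/CO | starting material
5 | (2E,4E)-3-methyl-5-(tributylstannyl)penta-2,4-dien-1-ol | CCCC[Sn](CCCC)(CCCC)/C=C/C(C)=C/CO | intermediate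
6 | tributyl[(1E,3E)-5-bromo-3-methylpenta-1,3-dien-1-yl]stannane | CCCC[Sn](CCCC)(CCCC)/C=C/C(C)=C/CBr | intermediate
7 | diethyl [(2E,4E)-3-methyl-5-(tributylstannyl)penta-2,4-dien-1-yl]phosphonate | CCCC[Sn](CCCC)(CCCC)/C=C/C(C)=C/CP(=O)(OCC)OCC | intermediate
8 | (R)-α-ionone, (3E)-4-[(1R)-2,6,6-trimethylcyclohex-2-en-1-yl]but-3-en-2-one | CC(=O)/C=C/[C@H]1C(C)=CCCC1(C)C | starting material
9 | 2-methyl-2-[(E)-2-[(1R)-2,6,6-trimethylcyclohex-2-en-1-yl]ethenyl]-1,3-dioxolane | CC1(/C=C/[C@H]2C(C)=CCCC2(C)C)OCCO1 | intermediate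
10 | (4R)-3,5,5-trimethyl-4-[(E)-2-(2-methyl-1,3-dioxolan-2-yl)ethenyl]cyclohex-2-en-1-one | CC1(/C=C/[C@H]2C(C)=CC(=O)CC2(C)C)OCCO1 | intermediate
11 | (1R,4R)-3,5,5-trimethyl-4-[(E)-2-(2-methyl-1,3-dioxolan-2-yl)ethenyl]cyclohex-2-en-1-ol | CC1(/C=C/[C@H]2C(C)=C[C@H](O)CC2(C)C)OCCO1 | intermediate
12 | (3R,6R)-3-hydroxy-α-ionone, (3E)-4-[(1R,4R)-4-hydroxy-2,6,6-trimethylcyclohex-2-en-1-yl]but-3-en-2-one | CC(=O)/C=C/[C@H]1C(C)=C[C@H](O)CC1(C)C | intermediate
13 | (1R,4R)-4-[(1E)-3-hydroxy-3-methylpenta-1,4-dien-1-yl]-3,5,5-trimethylcyclohex-2-en-1-ol (both carbinol epimers) | C=CC(C)(O)/C=C/[C@H]1C(C)=C[C@H](O)CC1(C)C | intermediate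
14 | (1R,4R)-4-[(1E)-3-hydroxy-3-methylpenta-1,4-dien-1-yl]-3,5,5-trimethylcyclohex-2-en-1-yl tetradecanoate (both carbinol epimers) | C=CC(C)(O)/C=C/[C@H]1C(C)=C[C@H](OC(=O)CCCCCCCCCCCCC)CC1(C)C | intermediate
15 | [(2E,4E)-3-methyl-5-[(1R,4R)-2,6,6-trimethyl-4-(tetradecanoyloxy)cyclohex-2-en-1-yl]penta-2,4-dien-1-yl]triphenylphosphonium bromide | c1ccccc1[P+](c1ccccc1)(c1ccccc1)C/C=C(C)/C=C/[C@H]1C(C)=C[C@H](OC(=O)CCCCCCCCCCCCC)CC1(C)C.[Br-] | intermediate
16 | (2E,4E,6E)-2,7-dimethylocta-2,4,6-trienedial (C10 dialdehyde) | O=C/C(C)=C/C=C/C=C(C)/C=O | starting material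
17 | phosphonium ylide of 15 | c1ccccc1[P+](c1ccccc1)(c1ccccc1)[CH-]/C=C(C)/C=C/[C@H]1C(C)=C[C@H](OC(=O)CCCCCCCCCCCCC)CC1(C)C | intermediate (not isolated)
18 | (2E,4E,6E,8E,10E,12E)-2,7,11-trimethyl-13-[(1R,4R)-2,6,6-trimethyl-4-(tetradecanoyloxy)cyclohex-2-en-1-yl]trideca-2,4,6,8,10,12-hexaenal (C25 aldehyde) | O=C/C(C)=C/C=C/C=C(C)/C=C/C=C(C)/C=C/[C@H]1C(C)=C[C@H](OC(=O)CCCCCCCCCCCCC)CC1(C)C | intermediate
19 | sodium carbanion of phosphonate 7 | [Na+].CCCC[Sn](CCCC)(CCCC)/C=C/C(C)=C/[CH-]P(=O)(OCC)OCC | intermediate (not isolated)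
20 | tributyl[(1E,3E,5E,7E,9E,11E,13E,15E,17E)-3,7,12,16-tetramethyl-18-[(1R,4R)-2,6,6-trimethyl-4-(tetradecanoyloxy)cyclohex-2-en-1-yl]octadeca-1,3,5,7,9,11,13,15,17-nonaen-1-yl]stannane (C31 stannane) | CCCC[Sn](CCCC)(CCCC)/C=C/C(C)=C/C=C/C(C)=C/C=C/C=C(C)/C=C/C=C(C)/C=C/[C@H]1C(C)=C[C@H](OC(=O)CCCCCCCCCCCCC)CC1(C)C | intermediate
21 | lutein dimyristate, (3R,3'R,6'R)-β,ε-carotene-3,3'-diyl ditetradecanoate | CCCCCCCCCCCCCC(=O)O[C@@H]1CC(C)=C(/C=C/C(C)=C/C=C/C(C)=C/C=C/C=C(C)/C=C/C=C(C)/C=C/[C@H]2C(C)=C[C@H](OC(=O)CCCCCCCCCCCCC)CC2(C)C)C(C)(C)C1 | target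

**Count and risks**

Total step count: 15. Longest linear sequence: 10 steps (steps 6 to 15, from 8 to 21).

Steps most likely to fail:

Step 15. Transmetalation at the hindered tetrasubstituted alkenylpalladium centre may be slow, so that the long polyenylstannane loses tin by protonolysis, homocouples or isomerises before it couples. Zerovalent palladium may also ionise the allylic ester of ring B. Fallback: the C6–C7 bond is made on the small, robust stannane instead and the halves are joined by olefination. Setting out from 3 and 7, the same Stille coupling (Pd2(dba)3, AsPh3, NMP) would give diethyl [(2E,4E)-3-methyl-5-[(4R)-2,6,6-trimethyl-4-(tetradecanoyloxy)cyclohex-1-en-1-yl]penta-2,4-dien-1-yl]phosphonate F1. Deprotonation with NaN(SiMe3)2 in THF at –78 °C would give its sodium carbanion F2 (not isolated). A Horner–Wadsworth–Emmons reaction of F2 with aldehyde 18 would form C11=C12 and come back to the route at 21.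

Step 8. Facial selectivity of hydride delivery may be poor if the catalyst's preference and the ring's own bias (axial methyl at C1', side chain at C6') are mismatched, giving much of the 3',6'-cis epimer. Fallback: both epimers are made usable. Setting out from 10, a Luche reduction (NaBH4, CeCl3·7H2O, MeOH, –40 °C) would give the two C3' epimers, separable as diastereomers. The trans epimer is 11 itself. The cis epimer, (1S,4R)-3,5,5-trimethyl-4-[(E)-2-(2-methyl-1,3-dioxolan-2-yl)ethenyl]cyclohex-2-en-1-ol F3, would be hydrolysed as in step 9 to (3S,6R)-3-hydroxy-α-ionone F4. Vinyl Grignard addition as in step 10 would give (1S,4R)-4-[(1E)-3-hydroxy-3-methylpenta-1,4-dien-1-yl]-3,5,5-trimethylcyclohex-2-en-1-ol F5. Mitsunobu esterification of F5 (tetradecanoic acid, PPh3, diisopropyl azodicarboxylate, THF, 0 °C) would acylate the secondary allylic alcohol with inversion at C3' and come back to the route at 14.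

Step 2. O-Sulfonylation of the hindered carbonyl may stall, or the cationic intermediate may undergo a 1,2-methyl shift from the neighbouring quaternary carbon before it loses the α-hydrogen. Fallback: kinetic enolate trapping on a silyl-protected ketone. Setting out from 1, silylation (t-BuMe2SiCl, imidazole, DMF) would give (4R,6R)-4-[(tert-butyldimethylsilyl)oxy]-2,2,6-trimethylcyclohexan-1-one F6. LiN(iPr)2 in THF at –78 °C would give the only possible lithium enolate F7 (not isolated). N-Phenylbis(trifluoromethanesulfonimide) would give (4R)-4-[(tert-butyldimethylsilyl)oxy]-2,6,6-trimethylcyclohex-1-en-1-yl trifluoromethanesulfonate F8. HF·pyridine in THF would give (4R)-4-hydroxy-2,6,6-trimethylcyclohex-1-en-1-yl trifluoromethanesulfonate F9. Acylation with tetradecanoyl chloride (pyridine, DMAP) would come back to the route at 3.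

Further compounds
F1 | step 15 | diethyl [(2E,4E)-3-methyl-5-[(4R)-2,6,6-trimethyl-4-(tetradecanoyloxy)cyclohex-1-en-1-yl]penta-2,4-dien-1-yl]phosphonate | CCCCCCCCCCCCCC(=O)O[C@@H]1CC(C)=C(/C=C/C(C)=C/CP(=O)(OCC)OCC)C(C)(C)C1
F2 | step 15 | sodium carbanion of F1 | [Na+].CCCCCCCCCCCCCC(=O)O[C@@H]1CC(C)=C(/C=C/C(C)=C/[CH-]P(=O)(OCC)OCC)C(C)(C)C1
F3 | step 8 | (1S,4R)-3,5,5-trimethyl-4-[(E)-2-(2-methyl-1,3-dioxolan-2-yl)ethenyl]cyclohex-2-en-1-ol | CC1(/C=C/[C@H]2C(C)=C[C@@H](O)CC2(C)C)OCCO1
F4 | step 8 | (3S,6R)-3-hydroxy-α-ionone | CC(=O)/C=C/[C@H]1C(C)=C[C@@H](O)CC1(C)C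
F5 | step 8 | (1S,4R)-4-[(1E)-3-hydroxy-3-methylpenta-1,4-dien-1-yl]-3,5,5-trimethylcyclohex-2-en-1-ol | C=CC(C)(O)/C=C/[C@H]1C(C)=C[C@@H](O)CC1(C)C
F6 | step 2 | (4R,6R)-4-[(tert-butyldimethylsilyl)oxy]-2,2,6-trimethylcyclohexan-1-one | C[C@@H]1C[C@@H](O[Si](C)(C)C(C)(C)C)CC(C)(C)C1=O
F7 | step 2 | lithium enolate of F6 | [Li+].CC(C)(C)[Si](C)(C)O[C@@H]1CC(C)=C([O-])C(C)(C)C1
F8 | step 2 | (4R)-4-[(tert-butyldimethylsilyl)oxy]-2,6,6-trimethylcyclohex-1-en-1-yl trifluoromethanesulfonate | CC(C)(C)[Si](C)(C)O[C@@H]1CC(C)=C(OS(=O)(=O)C(F)(F)F)C(C)(C)C1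
F9 | step 2 | (4R)-4-hydroxy-2,6,6-trimethylcyclohex-1-en-1-yl trifluoromethanesulfonate | O[C@@H]1CC(C)=C(OS(=O)(=O)C(F)(F)F)C(C)(C)C1
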